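The target (a para-quinone methide lactone) is traced back to a racemic 3-aryl-benzofuran-2(3H)-one whose benzene ring (ring A, C3a–C7a) carries an acetonide-bridged catechol at C5/C6 and bromine at C4 and C7. C4 and C7 face each other across ring A, each next to one oxygenated carbon, and both need the same phenyl group. One twofold Suzuki coupling with phenylboronic acid therefore forms both biaryl bonds in a single operation. The dibromide comes from benzene-1,2,4-triol and 4-hydroxymandelic acid, the hydroxyl pattern of the triol deciding where the lactone forms. Only the late oxidation, which leaves one enolic hydroxyl at C5, tells the two catechol oxygens apart.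

Key step: step 5

Remark: benzofuran numbering is used (O1, C2, C3, C3a, C4–C7, C7a). Ring A is the benzene ring of the benzofuranone, ring B the lactone, ring C the 4-oxygenated aryl group on C3. The target is read as the achiral 5-methoxy para-quinone methide (C3=C3a, C4=C5, C7=C7a, C6=O). C3 is sp3 and racemic in every intermediate up to 15 and becomes sp2 in step 7, so no stereocontrol is needed. Compound 2 is taken as the commercial racemate.

Step 1
Reactants: 1 benzene-1,2,4-triol; 2 4-hydroxymandelic acid (racemic)
Product: 4 5,6-dihydroxy-3-(4-hydroxyphenyl)benzofuran-2(3H)-one (racemic), via triol acid 3 (not isolated)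
Conditions: 1 (1.3 equiv), TsOH·H2O (10 mol %), toluene/1,4-dioxane, reflux, Dean–Stark trap, argon
Reagents that add atoms: none
Why: Acid ionises the para-hydroxybenzylic alcohol of 2 to a stabilised cation that attacks 1 at C5, its most nucleophilic carbon (ortho to the 4-OH, para to the 2-OH), and acid 3 then closes onto the neighbouring 4-OH (Friedel–Crafts alkylation followed by lactonisation); the C3 stereocentre forms without control, which is harmless because step 7 removes it.

Step 2
Reactants: 4 5,6-dihydroxy-3-(4-hydroxyphenyl)benzofuran-2(3H)-one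
Product: 5 acetonide of 5,6-dihydroxy-3-(4-hydroxyphenyl)benzofuran-2(3H)-one (racemic)
Conditions: 2,2-dimethoxypropane (5 equiv), TsOH·H2O (5 mol %), toluene, reflux through 4 Å MS (Soxhlet), argon
Reagents that add atoms: 2,2-dimethoxypropane, COC(C)(C)OC
Why: Acid-catalysed ketal exchange (acetonide formation) can close a five-membered dioxole only across the adjacent C5 and C6 hydroxyls, the lone 4′-phenol cannot form a cyclic ketal, and removal of methanol drives the equilibrium and keeps the lactone closed.

Step 3
Reactants: 5 acetonide of 5,6-dihydroxy-3-(4-hydroxyphenyl)benzofuran-2(3H)-one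
Product: 6 acetonide of 5,6-dihydroxy-3-[4-(pivaloyloxy)phenyl]benzofuran-2(3H)-one (racemic)
Conditions: PivCl (1.2 equiv), pyridine (3 equiv), CH2Cl2, 0 °C to rt
Reagents that add atoms: pivaloyl chloride, CC(C)(C)C(Cl)=O
Why: Pyridine-mediated O-acylation (esterification through the N-acylpyridinium ion) of the only free hydroxyl; pyridine is too weak a base to enolise the lactone, and the hindered ester deactivates ring C toward bromine and tolerates the base of step 5.

Step 4
Reactants: 6 acetonide of 5,6-dihydroxy-3-[4-(pivaloyloxy)phenyl]benzofuran-2(3H)-one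
Product: 8 acetonide of 4,7-dibromo-5,6-dihydroxy-3-[4-(pivaloyloxy)phenyl]benzofuran-2(3H)-one (racemic), via 7-bromo lactone 7 (not isolated)
Conditions: NBS (2.1 equiv), DMF, 0 °C to rt, dark
Reagents that add atoms: N-bromosuccinimide, O=C1CCC(=O)N1Br
Why: Electrophilic aromatic bromination: C7 and then C4 are the only unsubstituted carbons of ring A and each is ortho to a dioxole oxygen held coplanar by the ketal ring, whereas ring C is deactivated by its acyloxy group and the absence of base and light keeps NBS away from the enolisable C3–H.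

Step 5
Reactants: 8 acetonide of 4,7-dibromo-5,6-dihydroxy-3-[4-(pivaloyloxy)phenyl]benzofuran-2(3H)-one; 9 phenylboronic acid
Product: 11 acetonide of 5,6-dihydroxy-4,7-diphenyl-3-[4-(pivaloyloxy)phenyl]benzofuran-2(3H)-one (racemic), via 4-bromo-7-phenyl lactone 10 (not isolated)
Conditions: 9 (3 equiv), Pd(OAc)2 (5 mol %), SPhos (10 mol %), anhydrous K3PO4 (4 equiv), degassed toluene, 100 °C, argon; then 1 M HCl work-up
Reagents that add atoms: none
Why: Pd(OAc)2 is reduced in the flask from divalent palladium to zerovalent palladium, which, carried by the bulky electron-rich biaryl phosphine, inserts first into the less crowded C7–Br bond and then into C4–Br; transmetallation with phosphate-activated 9 and reductive elimination form the C7–phenyl and C4–phenyl bonds (Suzuki–Miyaura coupling). The closest known reaction type is the Suzuki coupling of di-ortho-substituted aryl bromides with dialkylbiarylphosphine ligands. No ring is closed and no stereocentre is made, and C3 stays racemic. The step needs complete twofold coupling without protodebromination, without palladium-mediated arylation at the C3 enolate or at an ortho C–H of ring C, and with lactone and pivalate intact. The substrate helps because the dioxole and ring B tie back the groups flanking each bromine, while arylation at C3 would have to build a quaternary carbon beside a di-ortho-substituted aryl group and should be far slower than transmetallation with excess unhindered 9. Anhydrous, poorly soluble K3PO4 keeps the enolate concentration low and spares both esters, and the acidic work-up recloses any lactone that has opened.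

Step 6
Reactants: 11 acetonide of 5,6-dihydroxy-4,7-diphenyl-3-[4-(pivaloyloxy)phenyl]benzofuran-2(3H)-one
Product: 14 5,6-dihydroxy-3-(4-hydroxyphenyl)-4,7-diphenylbenzofuran-2(3H)-one (racemic), via ring-opened hydroxy acid 12 (not isolated), via phenol acetonide lactone 13 (not isolated)
Conditions: LiOH·H2O (6 equiv), degassed THF/H2O, rt, argon; then HCl (to ca. 3 M), 60 °C; extracted under argon, used at once
Reagents that add atoms: none
Why: Saponification cleaves the aryl pivalate and opens the aryl lactone to the salt of 12, and acidification relactonises the 2-hydroxyaryl acetic acid to 13 and hydrolyses the catechol isopropylidene ketal (ester hydrolysis, lactonisation and ketal hydrolysis in one pot); air is excluded because the phenolates and the product catechol are electron-rich.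

Step 7
Reactants: 14 5,6-dihydroxy-3-(4-hydroxyphenyl)-4,7-diphenylbenzofuran-2(3H)-one
Product: 16 5-hydroxy-3-(4-hydroxyphenyl)-4,7-diphenylbenzofuran-2,6-dione (xylerythrin), via ortho-quinone 15 (not isolated)
Conditions: DDQ (1.0 equiv), 1,4-dioxane, rt, argon
Reagents that add atoms: none
Why: Quinone dehydrogenation of the catechol gives ortho-quinone 15, whose C3–H (alpha to the lactone carbonyl and vinylogous to the C5 carbonyl) shifts to O5 to give the fully conjugated para-quinone methide; this tautomerisation can place the carbonyl only at C6 (para to C3a) and the enolic hydroxyl only at C5, one equivalent of oxidant limits further oxidation of the 4′-phenol, and the C3 stereocentre is erased.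

Step 8
Reactants: 16 5-hydroxy-3-(4-hydroxyphenyl)-4,7-diphenylbenzofuran-2,6-dione
Product: 17 3-(4-hydroxyphenyl)-5-methoxy-4,7-diphenylbenzofuran-2,6-dione (CNP0282683.0)
Conditions: CH2N2 (1.05 equiv, Et2O solution), THF, −20 to 0 °C; excess quenched with AcOH
Reagents that add atoms: diazomethane, C=[N+]=[N-]
Why: O-methylation of an acid by diazomethane (proton transfer, then SN2 attack on the methyldiazonium ion): the 5-hydroxyl is a vinylogous carboxylic acid (conjugated through C4=C5 and C3=C3a to the lactone carbonyl) and should be much more acidic than the 4′-phenol, so one equivalent at low temperature should methylate it alone; the C6 oxygen carries no charge in the anion and the tetrasubstituted C=C bonds resist cycloaddition.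

Compound list
1 | benzene-1,2,4-triol | Oc1ccc(O)c(O)c1 | starting material
2 | 4-hydroxymandelic acid (racemic) | OC(C(=O)O)c1ccc(O)cc1 | starting material
3 | 2-(4-hydroxyphenyl)-2-(2,4,5-trihydroxyphenyl)acetic acid (racemic, not isolated) | OC(=O)C(c1ccc(O)cc1)c1cc(O)c(O)cc1O | intermediate
4 | 5,6-dihydroxy-3-(4-hydroxyphenyl)benzofuran-2(3H)-one (racemic) | O=C1Oc2cc(O)c(O)cc2C1c1ccc(O)cc1 | intermediate
5 | acetonide of 5,6-dihydroxy-3-(4-hydroxyphenyl)benzofuran-2(3H)-one (racemic) | CC1(C)Oc2cc3OC(=O)C(c4ccc(O)cc4)c3cc2O1 | intermediate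
6 | acetonide of 5,6-dihydroxy-3-[4-(pivaloyloxy)phenyl]benzofuran-2(3H)-one (racemic) | CC1(C)Oc2cc3OC(=O)C(c4ccc(OC(=O)C(C)(C)C)cc4)c3cc2O1 | intermediate
7 | acetonide of 7-bromo-5,6-dihydroxy-3-[4-(pivaloyloxy)phenyl]benzofuran-2(3H)-one (racemic, not isolated) | CC1(C)Oc2c(Br)c3OC(=O)C(c4ccc(OC(=O)C(C)(C)C)cc4)c3cc2O1 | intermediate
8 | acetonide of 4,7-dibromo-5,6-dihydroxy-3-[4-(pivaloyloxy)phenyl]benzofuran-2(3H)-one (racemic) | CC1(C)Oc2c(O1)c(Br)c1OC(=O)C(c3ccc(OC(=O)C(C)(C)C)cc3)c1c2Br | intermediate
9 | phenylboronic acid | OB(O)c1ccccc1 | starting material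
10 | acetonide of 4-bromo-5,6-dihydroxy-7-phenyl-3-[4-(pivaloyloxy)phenyl]benzofuran-2(3H)-one (racemic, not isolated) | CC1(C)Oc2c(O1)c(-c1ccccc1)c1OC(=O)C(c3ccc(OC(=O)C(C)(C)C)cc3)c1c2Br | intermediate
11 | acetonide of 5,6-dihydroxy-4,7-diphenyl-3-[4-(pivaloyloxy)phenyl]benzofuran-2(3H)-one (racemic) | CC1(C)Oc2c(O1)c(-c1ccccc1)c1OC(=O)C(c3ccc(OC(=O)C(C)(C)C)cc3)c1c2-c1ccccc1 | intermediate
12 | 2-(6-hydroxy-2,2-dimethyl-4,7-diphenyl-1,3-benzodioxol-5-yl)-2-(4-hydroxyphenyl)acetic acid (racemic, present as lithium salt, not isolated) | CC1(C)Oc2c(O1)c(-c1ccccc1)c(O)c(C(C(=O)O)c1ccc(O)cc1)c2-c1ccccc1 | intermediate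
13 | acetonide of 5,6-dihydroxy-3-(4-hydroxyphenyl)-4,7-diphenylbenzofuran-2(3H)-one (racemic, not isolated) | CC1(C)Oc2c(O1)c(-c1ccccc1)c1OC(=O)C(c3ccc(O)cc3)c1c2-c1ccccc1 | intermediate
14 | 5,6-dihydroxy-3-(4-hydroxyphenyl)-4,7-diphenylbenzofuran-2(3H)-one (racemic) | O=C1Oc2c(-c3ccccc3)c(O)c(O)c(-c3ccccc3)c2C1c1ccc(O)cc1 | intermediate
15 | 3-(4-hydroxyphenyl)-4,7-diphenylbenzofuran-2,5,6(3H)-trione (racemic ortho-quinone, not isolated) | O=C1C(=O)C(c2ccccc2)=C2OC(=O)C(c3ccc(O)cc3)C2=C1c1ccccc1 | intermediate
16 | 5-hydroxy-3-(4-hydroxyphenyl)-4,7-diphenylbenzofuran-2,6-dione (xylerythrin) | OC1=C(c2ccccc2)C2=C(c3ccc(O)cc3)C(=O)OC2=C(c2ccccc2)C1=O | intermediate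
17 | 3-(4-hydroxyphenyl)-5-methoxy-4,7-diphenylbenzofuran-2,6-dione (CNP0282683.0) | COC1=C(c2ccccc2)C2=C(c3ccc(O)cc3)C(=O)OC2=C(c2ccccc2)C1=O | target

Total step count: 8. Longest linear sequence: 8 steps (1 and 2 to 17; phenylboronic acid 9 enters at step 5).

Steps most likely to fail

Step 5. The second coupling at the more crowded C4–Br may stall, or the potassium enolate at C3 may divert palladium into loss of bromine without C–C bond formation. The fallback is a base-free Stille coupling, in which no enolate is ever formed. It sets out from 8, which with tributyl(phenyl)stannane (3 equiv) and Pd(P(t-Bu)3)2, a complex of zerovalent palladium, in 1,4-dioxane at 100 °C should give 11 directly. The route is rejoined at 11 and no new compound is made.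

Step 4. Substitution may spill over to the enolisable, doubly benzylic C3–H before the slower second ring bromination at C4 is complete. The fallback accepts this and corrects it afterwards. From 6, NBS (3.3 equiv, DMF, rt) should brominate all three positions to the acetonide of 3,4,7-tribromo-5,6-dihydroxy-3-[4-(pivaloyloxy)phenyl]benzofuran-2(3H)-one F1. Zinc dust in AcOH/THF at 0 °C then reduces only the tertiary alpha-bromo lactone C–Br bond, since aryl bromides are inert to these conditions. This returns to 8.

Step 8. Chemoselectivity between the two acidic hydroxyls may be lost, so that the 4′-phenol (itself activated by the quinone methide) is methylated as well. The fallback protects, methylates and unmasks. From 16, TBSCl (2.5 equiv) and imidazole in DMF should silylate both hydroxyls to the 5,4′-bis(tert-butyldimethylsilyl) ether of xylerythrin F2. Its 5-O-silyl group is a vinylogous silyl ester and should hydrolyse in aqueous AcOH/THF at 0 °C, leaving the 4′-O-tert-butyldimethylsilyl ether of xylerythrin F3. Diazomethane then methylates the only free hydroxyl to give the 4′-O-tert-butyldimethylsilyl ether of 5-O-methylxylerythrin F4. HF·pyridine in THF at 0 °C removes the aryl silyl ether under acidic, non-nucleophilic conditions and reaches 17.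

Further compounds
F0 | step 5 | none | none
F1 | step 4 | acetonide of 3,4,7-tribromo-5,6-dihydroxy-3-[4-(pivaloyloxy)phenyl]benzofuran-2(3H)-one (racemic) | CC1(C)Oc2c(O1)c(Br)c1OC(=O)C(Br)(c3ccc(OC(=O)C(C)(C)C)cc3)c1c2Br
F2 | step 8 | 5-(tert-butyldimethylsilyloxy)-3-[4-(tert-butyldimethylsilyloxy)phenyl]-4,7-diphenylbenzofuran-2,6-dione | CC(C)(C)[Si](C)(C)OC1=C(c2ccccc2)C2=C(c3ccc(O[Si](C)(C)C(C)(C)C)cc3)C(=O)OC2=C(c2ccccc2)C1=O
F3 | step 8 | 3-[4-(tert-butyldimethylsilyloxy)phenyl]-5-hydroxy-4,7-diphenylbenzofuran-2,6-dione | OC1=C(c2ccccc2)C2=C(c3ccc(O[Si](C)(C)C(C)(C)C)cc3)C(=O)OC2=C(c2ccccc2)C1=O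
F4 | step 8 | 3-[4-(tert-butyldimethylsilyloxy)phenyl]-5-methoxy-4,7-diphenylbenzofuran-2,6-dione | COC1=C(c2ccccc2)C2=C(c3ccc(O[Si](C)(C)C(C)(C)C)cc3)C(=O)OC2=C(c2ccccc2)C1=O
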